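**Assumption:** the target has no stereocentre (it is achiral and symmetric), so the SMILES is the full structure and no enantiocontrol is needed. The one stereocentre that appears on the way (compound 6) is racemic and is removed in step 3.

**Retrosynthetic overview**
1. The target is two gigantol units joined by a CH2 at the A-ring carbon para to OH. The last C–C bonds come from acid-mediated methylenation of an A-ring O-TIPS gigantol with formaldehyde, where the bulky silyl ether shields both positions ortho to it; desilylation follows.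
2. Key bond: each ArCH2–CH2Ar' bond is made from two aldehyde carbons. The N–H hydrazone of the A-ring aldehyde acts as a benzyl-anion equivalent (Ru-catalysed carbonyl umpolung, N2 loss) and adds to O-benzylvanillin.
3. One hydrogenolysis then removes the carbinol OH and the benzyl ether.
4. No ring is formed: all four benzene rings are bought. Order: A-ring silylation → A–B coupling → reduction → A–CH2–A bridging → deprotection.

**Route**

Step 1
Reactants: 1 3-hydroxy-5-methoxybenzaldehyde
Product: 2 3-methoxy-5-[(triisopropylsilyl)oxy]benzaldehyde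
Conditions: TIPSCl (1.2 equiv), imidazole (2 equiv), DMF, rt
Reagents that add atoms: triisopropylsilyl chloride, CC(C)[Si](Cl)(C(C)C)C(C)C
Why: Imidazole-promoted O-silylation of the only phenol; the TIPS ether masks the acidic OH for the base-mediated key step and later blocks the two ring positions ortho to it.

Step 2
Reactants: 2 3-methoxy-5-[(triisopropylsilyl)oxy]benzaldehyde (1.3 equiv); 3 hydrazine monohydrate; 4 4-(benzyloxy)-3-methoxybenzaldehyde (1.0 equiv)
Product: 6 rac-1-[4-(benzyloxy)-3-methoxyphenyl]-2-{3-methoxy-5-[(triisopropylsilyl)oxy]phenyl}ethan-1-ol, via aryl N–H hydrazone 5 (not isolated)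
Conditions: 3 (1.05 equiv per 2), THF, rt, 30 min; then 4, [Ru(p-cymene)Cl2]2 (1 mol%), dmpe (2 mol%), K3PO4 (25 mol%), THF, 45 °C
Reagents that add atoms: none
Why: Ru(II)/bisphosphine-catalysed carbonyl-umpolung addition of an N–H hydrazone to an aldehyde (Wolff–Kishner-type carbanion equivalent): the former C=O carbon of 2 becomes a benzyl nucleophile that attacks the C=O of 4 through a six-membered Ru-bound transition state with loss of N2, giving a racemic carbinol that step 3 erases.

Step 3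
Reactants: 6 rac-1-[4-(benzyloxy)-3-methoxyphenyl]-2-{3-methoxy-5-[(triisopropylsilyl)oxy]phenyl}ethan-1-ol
Product: 7 2-methoxy-4-(2-{3-methoxy-5-[(triisopropylsilyl)oxy]phenyl}ethyl)phenol
Conditions: H2 (3 bar), 10% Pd/C, EtOH–AcOH (10:1), 40 °C
Reagents that add atoms: none
Why: Pd-catalysed hydrogenolysis cleaves the benzyl ether and the para-oxygen-activated benzylic C–OH in one pot while the aryl silyl ether is inert; any stilbene formed by dehydration is hydrogenated to the same product.

Step 4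
Reactants: 7 2-methoxy-4-(2-{3-methoxy-5-[(triisopropylsilyl)oxy]phenyl}ethyl)phenol (2 equiv); 8 formaldehyde (as paraformaldehyde, 1 equiv CH2O)
Product: 10 bis{2-[2-(4-hydroxy-3-methoxyphenyl)ethyl]-6-methoxy-4-[(triisopropylsilyl)oxy]phenyl}methane, via hydroxymethyl arene 9 (not isolated)
Conditions: (CH2O)n, TFA (1 equiv), CH2Cl2 (0.5 M), 0 °C → rt
Reagents that add atoms: none
Why: Acid-catalysed hydroxymethylation followed by Friedel–Crafts benzylation (arene–formaldehyde condensation): the carbon para to OTIPS and ortho to OMe is the only doubly activated site not flanked by the silyl ether, so 9 ionises to a 2,4-dioxygenated benzyl cation that is captured at the same site of a second molecule of 7, and the singly activated guaiacol ring does not compete.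

Step 5
Reactants: 10 bis{2-[2-(4-hydroxy-3-methoxyphenyl)ethyl]-6-methoxy-4-[(triisopropylsilyl)oxy]phenyl}methane
Product: 11 bis{4-hydroxy-2-[2-(4-hydroxy-3-methoxyphenyl)ethyl]-6-methoxyphenyl}methane (target)
Conditions: TBAF (2.4 equiv), AcOH (2.4 equiv), THF, 0 °C → rt
Reagents that add atoms: none
Why: Fluoride-mediated cleavage of both aryl silyl ethers (Si–F bond formation), buffered with AcOH so the electron-rich phenolates are not exposed to air oxidation; no other group reacts and the product is the achiral target.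

**Compound list**
1 | 3-hydroxy-5-methoxybenzaldehyde | O=Cc1cc(O)cc(OC)c1 | starting material
2 | 3-methoxy-5-[(triisopropylsilyl)oxy]benzaldehyde | O=Cc1cc(OC)cc(O[Si](C(C)C)(C(C)C)C(C)C)c1 | intermediate
3 | hydrazine monohydrate | NN.O | starting material
4 | 4-(benzyloxy)-3-methoxybenzaldehyde (O-benzylvanillin) | O=Cc1ccc(OCc2ccccc2)c(OC)c1 | starting material
5 | (E)-{3-methoxy-5-[(triisopropylsilyl)oxy]benzylidene}hydrazine | N/N=C/c1cc(OC)cc(O[Si](C(C)C)(C(C)C)C(C)C)c1 | intermediate
6 | rac-1-[4-(benzyloxy)-3-methoxyphenyl]-2-{3-methoxy-5-[(triisopropylsilyl)oxy]phenyl}ethan-1-ol | OC(Cc1cc(OC)cc(O[Si](C(C)C)(C(C)C)C(C)C)c1)c1ccc(OCc2ccccc2)c(OC)c1 | intermediate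
7 | 2-methoxy-4-(2-{3-methoxy-5-[(triisopropylsilyl)oxy]phenyl}ethyl)phenol | COc1cc(CCc2cc(OC)cc(O[Si](C(C)C)(C(C)C)C(C)C)c2)ccc1O | intermediate
8 | formaldehyde (paraformaldehyde) | C=O | starting material
9 | 4-(2-{2-(hydroxymethyl)-3-methoxy-5-[(triisopropylsilyl)oxy]phenyl}ethyl)-2-methoxyphenol | COc1cc(CCc2cc(O[Si](C(C)C)(C(C)C)C(C)C)cc(OC)c2CO)ccc1O | intermediate
10 | bis{2-[2-(4-hydroxy-3-methoxyphenyl)ethyl]-6-methoxy-4-[(triisopropylsilyl)oxy]phenyl}methane | COc1cc(CCc2cc(O[Si](C(C)C)(C(C)C)C(C)C)cc(OC)c2Cc2c(CCc3ccc(O)c(OC)c3)cc(O[Si](C(C)C)(C(C)C)C(C)C)cc2OC)ccc1O | intermediate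
11 | bis{4-hydroxy-2-[2-(4-hydroxy-3-methoxyphenyl)ethyl]-6-methoxyphenyl}methane | COc1cc(CCc2cc(O)cc(OC)c2Cc2c(CCc3ccc(O)c(OC)c3)cc(O)cc2OC)ccc1O | target

**Totals:** 5 steps; longest linear sequence 5 steps (1 → 2 → 6 → 7 → 10 → 11), with 4 entering at step 2.

**Steps most likely to fail**

1. Step 4 (methylene bridging). The risks are attack para to OMe instead of para to OTIPS, intramolecular closure of the benzyl cation onto the guaiacol ring to give a dibenzosuberane, and partial desilylation. The fallback sets out from 7 and comes back at 11, fixing the regiochemistry with a halogen and making the bridge by carbonyl addition. The guaiacol OH of 7 is silylated (TIPSCl, imidazole, DMF) to triisopropyl[2-methoxy-4-(2-{3-methoxy-5-[(triisopropylsilyl)oxy]phenyl}ethyl)phenoxy]silane F1. NBS (1.0 equiv, MeCN, 0 °C) brominates the doubly activated ring para to OTIPS to give {4-[2-(2-bromo-3-methoxy-5-[(triisopropylsilyl)oxy]phenyl)ethyl]-2-methoxyphenoxy}triisopropylsilane F2, and isomers can be removed at this stage. Br/Li exchange (n-BuLi, THF, −78 °C) and addition of ethyl formate (0.5 equiv) give bis{6-methoxy-2-[2-(3-methoxy-4-[(triisopropylsilyl)oxy]phenyl)ethyl]-4-[(triisopropylsilyl)oxy]phenyl}methanol F3. Ionic hydrogenation (Et3SiH, TFA, CH2Cl2, 0 °C) gives bis{6-methoxy-2-[2-(3-methoxy-4-[(triisopropylsilyl)oxy]phenyl)ethyl]-4-[(triisopropylsilyl)oxy]phenyl}methane F4. TBAF/AcOH in THF then removes all four silyl groups to give 11.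

2. Step 2 (Ru-catalysed hydrazone addition). The risks are mixed azine formation, Wolff–Kishner reduction of 5 to the toluene, and low electrophilicity of electron-rich 4. The fallback sets out from 2 and 4 and comes back at 7, keeping the polarity-reversed bond formation but with a stoichiometric lithiated dithiane (Corey–Seebach acyl anion). Aldehyde 2 with propane-1,3-dithiol and catalytic BF3·OEt2 in CH2Cl2 gives 2-{3-methoxy-5-[(triisopropylsilyl)oxy]phenyl}-1,3-dithiane F5. Aldehyde 4 is reduced (NaBH4, MeOH) to [4-(benzyloxy)-3-methoxyphenyl]methanol F6 and converted (SOCl2, CH2Cl2, 0 °C) into 1-(benzyloxy)-4-(chloromethyl)-2-methoxybenzene F7. F5 is lithiated (n-BuLi, THF, −78 °C) and alkylated with F7 to give 2-[4-(benzyloxy)-3-methoxybenzyl]-2-{3-methoxy-5-[(triisopropylsilyl)oxy]phenyl}-1,3-dithiane F8. Raney nickel under H2 in refluxing EtOH removes the sulfur and the benzyl ether to give 7.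

3. Step 3 (double hydrogenolysis). The risk is that the benzylic C–OH cleavage stalls after debenzylation. The fallback sets out from 6 and comes back at 7, replacing hydrogenolysis by elimination then hydrogenation. Catalytic p-TsOH in toluene at 80 °C dehydrates the p-alkoxybenzylic alcohol to (E)-{3-[4-(benzyloxy)-3-methoxystyryl]-5-methoxyphenoxy}triisopropylsilane F9. H2 over Pd/C in EtOAc then saturates the alkene and cleaves the benzyl ether to give 7.

**Further compounds**
F1 | step 4 | triisopropyl[2-methoxy-4-(2-{3-methoxy-5-[(triisopropylsilyl)oxy]phenyl}ethyl)phenoxy]silane | COc1cc(CCc2cc(OC)cc(O[Si](C(C)C)(C(C)C)C(C)C)c2)ccc1O[Si](C(C)C)(C(C)C)C(C)C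
F2 | step 4 | {4-[2-(2-bromo-3-methoxy-5-[(triisopropylsilyl)oxy]phenyl)ethyl]-2-methoxyphenoxy}triisopropylsilane | COc1cc(CCc2cc(O[Si](C(C)C)(C(C)C)C(C)C)cc(OC)c2Br)ccc1O[Si](C(C)C)(C(C)C)C(C)C
F3 | step 4 | bis{6-methoxy-2-[2-(3-methoxy-4-[(triisopropylsilyl)oxy]phenyl)ethyl]-4-[(triisopropylsilyl)oxy]phenyl}methanol | COc1cc(CCc2cc(O[Si](C(C)C)(C(C)C)C(C)C)cc(OC)c2C(O)c2c(CCc3ccc(O[Si](C(C)C)(C(C)C)C(C)C)c(OC)c3)cc(O[Si](C(C)C)(C(C)C)C(C)C)cc2OC)ccc1O[Si](C(C)C)(C(C)C)C(C)C
F4 | step 4 | bis{6-methoxy-2-[2-(3-methoxy-4-[(triisopropylsilyl)oxy]phenyl)ethyl]-4-[(triisopropylsilyl)oxy]phenyl}methane | COc1cc(CCc2cc(O[Si](C(C)C)(C(C)C)C(C)C)cc(OC)c2Cc2c(CCc3ccc(O[Si](C(C)C)(C(C)C)C(C)C)c(OC)c3)cc(O[Si](C(C)C)(C(C)C)C(C)C)cc2OC)ccc1O[Si](C(C)C)(C(C)C)C(C)C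
F5 | step 2 | 2-{3-methoxy-5-[(triisopropylsilyl)oxy]phenyl}-1,3-dithiane | COc1cc(cc(O[Si](C(C)C)(C(C)C)C(C)C)c1)C1SCCCS1
F6 | step 2 | [4-(benzyloxy)-3-methoxyphenyl]methanol | COc1cc(CO)ccc1OCc1ccccc1
F7 | step 2 | 1-(benzyloxy)-4-(chloromethyl)-2-methoxybenzene | COc1cc(CCl)ccc1OCc1ccccc1
F8 | step 2 | 2-[4-(benzyloxy)-3-methoxybenzyl]-2-{3-methoxy-5-[(triisopropylsilyl)oxy]phenyl}-1,3-dithiane | COc1cc(CC2(SCCCS2)c2cc(OC)cc(O[Si](C(C)C)(C(C)C)C(C)C)c2)ccc1OCc1ccccc1
F9 | step 3 | (E)-{3-[4-(benzyloxy)-3-methoxystyryl]-5-methoxyphenoxy}triisopropylsilane | COc1cc(/C=C/c2cc(OC)cc(O[Si](C(C)C)(C(C)C)C(C)C)c2)ccc1OCc1ccccc1
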